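**Retrosynthetic overview**
1. Numbering: C1 = ester-bearing CH, C2=C3, C4 = sp2 fusion carbon, C5 = vinylic CH, C6 = C=O, C7 = CHOH, C8 = CH2, C9 = C(CH3), C10 = CH(CH3). The strategy rests on ring A carrying C1–O, C10–CH3 and C9–CH3 all cis on three contiguous carbons: a CH2 tethered through silicon to the C1 oxygen can be delivered to C10 across a C9=C10 alkene, leaving a C9 radical that closes ring B.
2. Last disconnections: C7–OH (Rubottom oxidation of the C6 dienone), the C1–O ester bond (Yamaguchi; acid from Sharpless epoxidation and a Heck reaction), then C2=C3 and C4=C5 (two Saegusa oxidations of a cis-decalone).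
3. Key disconnection: C10–CH3 (as C10–CH2–Si) and C8–C9, both formed in one tin-hydride radical cascade from a monocyclic bromomethylsilyl ether carrying a vinyl ketone chain at C4; protodesilylation then gives C10–CH3 and C1–OH.
4. Cascade precursor from 2-methylcyclohex-2-enone: CBS reduction, Johnson–Claisen (sets C4), allylic oxidation, α-bromination/CBS/debromination (sets C1 trans to C4), Weinreb amide/vinyl Grignard, O-silylation.
5. Ring order: ring A comes from the starting material; the temporary siloxane ring and ring B form together in the key step.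

Key step: step 10

Remark: only the trans-1,4 isomer (1S,4R) of the cascade precursor is carried forward, because then the C4 chain and the siloxane lie on opposite faces and both favour the same C9 configuration; C4 itself is erased when C4=C5 is introduced.

**Route**

Step 1
Reactants: 1 2-methylcyclohex-2-en-1-one
Product: 2 (R)-2-methylcyclohex-2-en-1-ol
Conditions: (S)-Me-CBS (10 mol%), BH3·SMe2, THF, –20 °C; MeOH
Reagents that add atoms: none
Why: CBS reduction in which the α-methyl-substituted alkenyl arm acts as the large group, so the (S)-oxazaborolidine should deliver hydride to give the (R)-allylic alcohol that later fixes C4.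

Step 2
Reactants: 2 (R)-2-methylcyclohex-2-en-1-ol; 3 triethyl orthoacetate
Product: 5 ethyl 2-[(1R)-2-methylcyclohex-2-en-1-yl]acetate, via ketene acetal 4 (not isolated)
Conditions: EtCO2H (cat.), neat, 140 °C, EtOH distilled off
Reagents that add atoms: none
Why: Johnson–Claisen rearrangement, suprafacial across the allyl unit, so the carbinol configuration is transferred to the new C–C bond at the ring carbon that becomes C4 while the alkene moves to C9=C10.

Step 3
Reactants: 5 ethyl 2-[(1R)-2-methylcyclohex-2-en-1-yl]acetate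
Product: 6 ethyl 2-[(1R)-2-methyl-4-oxocyclohex-2-en-1-yl]acetate
Conditions: Rh2(cap)4 (1 mol%), t-BuOOH, K2CO3, CH2Cl2, rt
Reagents that add atoms: tert-butyl hydroperoxide, CC(C)(C)OO
Why: Peroxy-radical allylic C–H oxidation at the ring methylene next to the less substituted alkene terminus; the tertiary allylic C–H at the stereocentre is pseudoequatorial and poorly aligned, so the enone should form without touching C4.

Step 4
Reactants: 6 ethyl 2-[(1R)-2-methyl-4-oxocyclohex-2-en-1-yl]acetate
Product: 8 ethyl 2-[(1R)-3-bromo-2-methyl-4-oxocyclohex-2-en-1-yl]acetate, via dibromide 7 (not isolated)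
Conditions: Br2, CH2Cl2, 0 °C; Et3N, 0 °C → rt
Reagents that add atoms: bromine, BrBr
Why: Bromine addition to the enone and E1cB loss of HBr give the α-bromo enone, which makes the alkenyl arm unambiguously the large group for the next reduction.

Step 5
Reactants: 8 ethyl 2-[(1R)-3-bromo-2-methyl-4-oxocyclohex-2-en-1-yl]acetate
Product: 9 ethyl 2-[(1R,4S)-3-bromo-4-hydroxy-2-methylcyclohex-2-en-1-yl]acetate
Conditions: (R)-Me-CBS (20 mol%), BH3·SMe2, THF, –20 °C; MeOH
Reagents that add atoms: none
Why: CBS reduction under reagent control: with the (R)-oxazaborolidine and the bromoalkenyl arm as large group, hydride should add to give the (S)-carbinol (C1), trans to the C4 side chain.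

Step 6
Reactants: 9 ethyl 2-[(1R,4S)-3-bromo-4-hydroxy-2-methylcyclohex-2-en-1-yl]acetate
Product: 10 ethyl 2-[(1R,4S)-4-hydroxy-2-methylcyclohex-2-en-1-yl]acetate
Conditions: Pd(OAc)2 (5 mol%), PPh3, HCO2H, Et3N, DMF, 70 °C
Reagents that add atoms: none
Why: Palladium-catalysed formate hydrogenolysis of the vinyl bromide (oxidative addition, formate decarboxylation, C–H reductive elimination) leaves ester, alcohol and both stereocentres untouched.

Step 7
Reactants: 10 ethyl 2-[(1R,4S)-4-hydroxy-2-methylcyclohex-2-en-1-yl]acetate; 11 N,O-dimethylhydroxylamine hydrochloride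
Product: 12 2-[(1R,4S)-4-hydroxy-2-methylcyclohex-2-en-1-yl]-N-methoxy-N-methylacetamide
Conditions: i-PrMgCl (excess), THF, –20 → 0 °C
Reagents that add atoms: none
Why: Direct ester-to-Weinreb-amide aminolysis by the magnesium amide made in the flask; the free hydroxyl is only deprotonated.

Step 8
Reactants: 12 2-[(1R,4S)-4-hydroxy-2-methylcyclohex-2-en-1-yl]-N-methoxy-N-methylacetamide; 13 vinylmagnesium bromide
Product: 14 1-[(1R,4S)-4-hydroxy-2-methylcyclohex-2-en-1-yl]but-3-en-2-one
Conditions: THF, 0 °C; inverse quench into cold 1 M HCl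
Reagents that add atoms: none
Why: Weinreb ketone synthesis: addition stops at the chelated tetrahedral intermediate, and the acidic inverse quench protonates the released amine so that it cannot add to the vinyl ketone.

Step 9
Reactants: 14 1-[(1R,4S)-4-hydroxy-2-methylcyclohex-2-en-1-yl]but-3-en-2-one; 15 (bromomethyl)chlorodimethylsilane
Product: 16 1-[(1R,4S)-4-{[(bromomethyl)dimethylsilyl]oxy}-2-methylcyclohex-2-en-1-yl]but-3-en-2-one
Conditions: Et3N, CH2Cl2, 0 °C
Reagents that add atoms: none
Why: O-Silylation of the secondary allylic alcohol with the chlorosilane; triethylamine is chosen because it cannot add irreversibly to the vinyl ketone.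

Step 10
Reactants: 16 1-[(1R,4S)-4-{[(bromomethyl)dimethylsilyl]oxy}-2-methylcyclohex-2-en-1-yl]but-3-en-2-one
Product: 17 tricyclic siloxane ketone: cis-fused 9-methyldecal-6-one in which the C1 oxygen and a CH2 on C10 are bridged by SiMe2 (1S,4R,9S,10R in the numbering above; C1–O, C10–CH2, C9–CH3 and C4–H all on one face)
Conditions: Bu3SnH, AIBN (syringe pump, 8 h), PhH (5 mM), 80 °C
Reagents that add atoms: none
Why: Bu3Sn• abstracts bromine and the α-silyl radical, held by the C1 oxygen, adds 5-exo-trig to C10 on the oxygen face to give the tertiary C9 radical; this nucleophilic radical adds 6-endo-trig to the unsubstituted β-carbon C8 of the vinyl ketone, and the C7 α-keto radical is reduced by the stannane. The closest known chemistry is the silicon-tethered radical cyclisation of (bromomethyl)silyl ethers of allylic alcohols, run in tandem with an intramolecular Giese addition to an enone. Ring closures: siloxane ring 5-exo-trig, ring B 6-endo-trig (5-exo attack at C7 is disfavoured by polarity and would give a primary radical). C10 is set by the tether (CH2 cis to C1–O); C9 is set because the C4 chain reaches only its own face, which is also the face anti to the new C10–CH2 bond, so the fusion is cis and the C9 methyl ends up cis to the C10 methylene; C4 is untouched. The step needs 5-exo over 6-endo in the first closure (secured by the C9 methyl, which blocks attack at C9 and stabilises the radical formed) and bromine abstraction over stannyl addition to the enone (secured by slow stannane addition at high dilution).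

Step 11
Reactants: 17 tricyclic siloxane ketone
Product: 18 (4aS,5R,6S,8aR)-6-hydroxy-4a,5-dimethyloctahydronaphthalen-2(1H)-one
Conditions: TBAF (5 equiv), DMF, 70 °C
Reagents that add atoms: none
Why: Fluoride-mediated protodesilylation of the oxasilolane: fluoride attack at silicon opens the Si–O bond and the C–Si bond is protonolysed, turning the tethered CH2 into the C10 methyl with C1–OH cis to it.

Step 12
Reactants: 18 (4aS,5R,6S,8aR)-6-hydroxy-4a,5-dimethyloctahydronaphthalen-2(1H)-one
Product: 21 (4aR,5R,6S)-6-hydroxy-4a,5-dimethyl-4,4a,5,6,7,8-hexahydronaphthalen-2(3H)-one, via bis-TMS enol ether 19 (not isolated), via enone TMS ether 20 (not isolated)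
Conditions: TMSCl, NaI, Et3N, MeCN, rt; Pd(OAc)2 (1.1 equiv), MeCN, rt; citric acid, MeOH
Reagents that add atoms: none
Why: Saegusa–Ito oxidation: under equilibrating conditions the cis-fused ketone should enolise toward the ring fusion (C5), as cis-fused 3-keto steroids do, and Pd(II) removes the C4 hydrogen to give the C4=C5 enone, the C1 hydroxyl being masked in the same pot as its TMS ether.

Step 13
Reactants: 21 (4aR,5R,6S)-6-hydroxy-4a,5-dimethyl-4,4a,5,6,7,8-hexahydronaphthalen-2(3H)-one
Product: 24 (4aR,5R,6S)-6-hydroxy-4a,5-dimethyl-4,4a,5,6-tetrahydronaphthalen-2(3H)-one, via bis-TMS dienol ether 22 (not isolated), via dienone TMS ether 23 (not isolated)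
Conditions: TMSCl, NaI, Et3N, MeCN, rt; Pd(OAc)2 (1.1 equiv), MeCN, rt; citric acid, MeOH
Reagents that add atoms: none
Why: Second Saegusa–Ito oxidation: the extended (thermodynamic) dienol ether is palladated at C3 and β-hydride elimination from C2 gives the linear C2=C3/C4=C5 dienone.

Step 14
Reactants: 25 1-butyne
Product: 28 (E)-3-methylpent-2-en-1-ol, via alkenylalane 26 (not isolated), via lithium alanate 27 (not isolated)
Conditions: Me3Al, Cp2ZrCl2 (20 mol%), CH2Cl2, 0 °C → rt; n-BuLi, THF, –78 °C; (CH2O)n, rt; aq. HCl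
Reagents that add atoms: trimethylaluminium, C[Al](C)C; formaldehyde (from paraformaldehyde), C=O
Why: Negishi carboalumination: syn addition of Me–Al across the terminal alkyne gives the (E)-alkenylalane, whose ate complex is hydroxymethylated with retention of alkene geometry.

Step 15
Reactants: 28 (E)-3-methylpent-2-en-1-ol
Product: 29 [(2R,3R)-3-ethyl-3-methyloxiran-2-yl]methanol
Conditions: Ti(OiPr)4 (5 mol%), D-(–)-DET (6 mol%), t-BuOOH, 4 Å MS, CH2Cl2, –20 °C
Reagents that add atoms: tert-butyl hydroperoxide, CC(C)(C)OO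
Why: Sharpless asymmetric epoxidation: with D-(–)-diethyl tartrate this (E)-3,3-disubstituted allylic alcohol should give the (2R,3R)-epoxide, the mirror image of the face selectivity of geraniol with the L-tartrate.

Step 16
Reactants: 29 [(2R,3R)-3-ethyl-3-methyloxiran-2-yl]methanol
Product: 30 (2S,3R)-3-ethyl-2-(iodomethyl)-3-methyloxirane
Conditions: PPh3, I2, imidazole, CH2Cl2, 0 °C
Reagents that add atoms: iodine, II
Why: Appel-type iodination (SN2 at the primary CH2) under imidazole buffering leaves the epoxide and both stereocentres intact; the C2 descriptor changes only through CIP priorities.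

Step 17
Reactants: 30 (2S,3R)-3-ethyl-2-(iodomethyl)-3-methyloxirane
Product: 31 (R)-3-methylpent-1-en-3-ol
Conditions: Zn dust, EtOH, reflux
Reagents that add atoms: none
Why: Reductive β-elimination: zinc insertion into the C–I bond opens the epoxide to the tertiary allylic alcohol without breaking the C–O bond at the quaternary carbon, so its configuration is retained.

Step 18
Reactants: 31 (R)-3-methylpent-1-en-3-ol; 32 ethyl (E)-3-iodoacrylate
Product: 33 ethyl (2E,4E,6R)-6-hydroxy-6-methylocta-2,4-dienoate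
Conditions: Pd(OAc)2 (5 mol%), Ag2CO3, MeCN, 50 °C
Reagents that add atoms: none
Why: Heck reaction: the alkenylpalladium adds to the terminal alkene carbon and β-hydride elimination can only give the (E)-diene because the carbinol carbon carries no hydrogen, while the (E)-geometry of the iodoacrylate is retained.

Step 19
Reactants: 33 ethyl (2E,4E,6R)-6-hydroxy-6-methylocta-2,4-dienoate
Product: 34 ethyl (2E,4E,6R)-6-methyl-6-[(triethylsilyl)oxy]octa-2,4-dienoate
Conditions: TESOTf, 2,6-lutidine, CH2Cl2, 0 °C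
Reagents that add atoms: triethylsilyl trifluoromethanesulfonate, CC[Si](CC)(CC)OS(=O)(=O)C(F)(F)F
Why: Silylation of the tertiary alcohol with the silyl triflate keeps it from being acylated in the later esterification.

Step 20
Reactants: 34 ethyl (2E,4E,6R)-6-methyl-6-[(triethylsilyl)oxy]octa-2,4-dienoate
Product: 35 (2E,4E,6R)-6-methyl-6-[(triethylsilyl)oxy]octa-2,4-dienoic acid
Conditions: LiOH, THF/MeOH/H2O, rt; 1 M HCl to pH 4
Reagents that add atoms: lithium hydroxide, [Li+].[OH-]
Why: Ester saponification; the tertiary TES ether and the diene should survive aqueous LiOH and a brief mild acidification.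

Step 21
Reactants: 35 (2E,4E,6R)-6-methyl-6-[(triethylsilyl)oxy]octa-2,4-dienoic acid; 24 (4aR,5R,6S)-6-hydroxy-4a,5-dimethyl-4,4a,5,6-tetrahydronaphthalen-2(3H)-one
Product: 37 (1R,2S,8aR)-1,8a-dimethyl-6-oxo-1,2,6,7,8,8a-hexahydronaphthalen-2-yl (2E,4E,6R)-6-methyl-6-[(triethylsilyl)oxy]octa-2,4-dienoate, via mixed anhydride 36 (not isolated)
Conditions: 2,4,6-Cl3C6H2COCl, Et3N, THF, rt; then 24, DMAP, PhMe, rt
Reagents that add atoms: none
Why: Yamaguchi esterification: DMAP attacks the less hindered dienoyl carbonyl of the mixed anhydride and the acylpyridinium acylates the hindered pseudoaxial C1 alcohol with retention at C1.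

Step 22
Reactants: 37 (1R,2S,8aR)-1,8a-dimethyl-6-oxo-1,2,6,7,8,8a-hexahydronaphthalen-2-yl (2E,4E,6R)-6-methyl-6-[(triethylsilyl)oxy]octa-2,4-dienoate
Product: 40 (1R,2S,7R,8aR)-7-hydroxy-1,8a-dimethyl-6-oxo-1,2,6,7,8,8a-hexahydronaphthalen-2-yl (2E,4E,6R)-6-hydroxy-6-methylocta-2,4-dienoate, via TMS trienol ether 38 (not isolated), via silyloxy ketone 39 (not isolated)
Conditions: LiHMDS, TMSCl, THF, –78 °C; mCPBA, NaHCO3, CH2Cl2, –20 °C; HF·pyridine, THF, 0 °C
Reagents that add atoms: 3-chloroperoxybenzoic acid, OOC(=O)c1cccc(Cl)c1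
Why: Rubottom oxidation: C7 is the only enolisable α-carbon, the electron-rich silyl enol ether is epoxidised in preference to the electron-poor dienone and dienoate alkenes on the face anti to the axial C9 methyl (which sets C7 as R), and HF·pyridine then removes the TMS and TES groups.

**Compound list**
1 | 2-methylcyclohex-2-en-1-one | CC1=CCCCC1=O | starting material
2 | (R)-2-methylcyclohex-2-en-1-ol | O[C@H]1C(C)=CCCC1 | intermediate
3 | triethyl orthoacetate | CC(OCC)(OCC)OCC | starting material
4 | (R)-6-[(1-ethoxyvinyl)oxy]-1-methylcyclohex-1-ene (mixed ketene acetal of 2) | C=C(OCC)O[C@H]1C(C)=CCCC1 | intermediate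
5 | ethyl 2-[(1R)-2-methylcyclohex-2-en-1-yl]acetate | CCOC(=O)C[C@@H]1C(C)=CCCC1 | intermediate
6 | ethyl 2-[(1R)-2-methyl-4-oxocyclohex-2-en-1-yl]acetate | CCOC(=O)C[C@@H]1C(C)=CC(=O)CC1 | intermediate
7 | ethyl 2-[(1R)-2,3-dibromo-2-methyl-4-oxocyclohexyl]acetate (diastereomer mixture at C2/C3) | CCOC(=O)C[C@@H]1C(C)(Br)C(Br)C(=O)CC1 | intermediate
8 | ethyl 2-[(1R)-3-bromo-2-methyl-4-oxocyclohex-2-en-1-yl]acetate | CCOC(=O)C[C@@H]1C(C)=C(Br)C(=O)CC1 | intermediate
9 | ethyl 2-[(1R,4S)-3-bromo-4-hydroxy-2-methylcyclohex-2-en-1-yl]acetate | CCOC(=O)C[C@@H]1C(C)=C(Br)[C@@H](O)CC1 | intermediate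
10 | ethyl 2-[(1R,4S)-4-hydroxy-2-methylcyclohex-2-en-1-yl]acetate | CCOC(=O)C[C@@H]1C(C)=C[C@@H](O)CC1 | intermediate
11 | N,O-dimethylhydroxylamine hydrochloride | CNOC.Cl | starting material
12 | 2-[(1R,4S)-4-hydroxy-2-methylcyclohex-2-en-1-yl]-N-methoxy-N-methylacetamide | CON(C)C(=O)C[C@@H]1C(C)=C[C@@H](O)CC1 | intermediate
13 | vinylmagnesium bromide | C=C[Mg]Br | starting material
14 | 1-[(1R,4S)-4-hydroxy-2-methylcyclohex-2-en-1-yl]but-3-en-2-one | C=CC(=O)C[C@@H]1C(C)=C[C@@H](O)CC1 | intermediate
15 | (bromomethyl)chlorodimethylsilane | C[Si](C)(Cl)CBr | starting material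
16 | 1-[(1R,4S)-4-{[(bromomethyl)dimethylsilyl]oxy}-2-methylcyclohex-2-en-1-yl]but-3-en-2-one | BrC[Si](C)(C)O[C@H]1CC[C@H](CC(=O)C=C)C(C)=C1 | intermediate
17 | tricyclic siloxane ketone (cis-fused 9-methyldecal-6-one, C1–O–SiMe2–CH2–C10 bridge; 1S,4R,9S,10R) | C[Si]1(C)C[C@H]2[C@@H](O1)CC[C@@H]3CC(=O)CC[C@]23C | intermediate
18 | (4aS,5R,6S,8aR)-6-hydroxy-4a,5-dimethyloctahydronaphthalen-2(1H)-one | C[C@H]1[C@@H](O)CC[C@@H]2CC(=O)CC[C@]12C | intermediate
19 | C5=C6 trimethylsilyl enol ether and C1 TMS ether of 18 | C[C@H]1[C@@H](O[Si](C)(C)C)CC[C@@H]2C=C(O[Si](C)(C)C)CC[C@]12C | intermediate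
20 | C1 TMS ether of 21 | C[C@H]1[C@@H](O[Si](C)(C)C)CCC2=CC(=O)CC[C@]12C | intermediate
21 | (4aR,5R,6S)-6-hydroxy-4a,5-dimethyl-4,4a,5,6,7,8-hexahydronaphthalen-2(3H)-one | C[C@H]1[C@@H](O)CCC2=CC(=O)CC[C@]12C | intermediate
22 | C6-O-TMS 3,5-dienol ether (C3=C4, C5=C6) and C1 TMS ether of 21 | C[C@H]1[C@@H](O[Si](C)(C)C)CC=C2C=C(O[Si](C)(C)C)CC[C@]12C | intermediate
23 | C1 TMS ether of 24 | C[C@H]1[C@@H](O[Si](C)(C)C)C=CC2=CC(=O)CC[C@]12C | intermediate
24 | (4aR,5R,6S)-6-hydroxy-4a,5-dimethyl-4,4a,5,6-tetrahydronaphthalen-2(3H)-one | C[C@H]1[C@@H](O)C=CC2=CC(=O)CC[C@]12C | intermediate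
25 | 1-butyne | CCC#C | starting material
26 | (E)-dimethyl(2-methylbut-1-en-1-yl)alane | CC/C(C)=C/[Al](C)C | intermediate
27 | lithium (E)-butyldimethyl(2-methylbut-1-en-1-yl)aluminate | CC/C(C)=C/[Al-](C)(C)CCCC.[Li+] | intermediate
28 | (E)-3-methylpent-2-en-1-ol | CC/C(C)=C/CO | intermediate
29 | [(2R,3R)-3-ethyl-3-methyloxiran-2-yl]methanol | CC[C@@]1(C)O[C@@H]1CO | intermediate
30 | (2S,3R)-3-ethyl-2-(iodomethyl)-3-methyloxirane | CC[C@@]1(C)O[C@@H]1CI | intermediate
31 | (R)-3-methylpent-1-en-3-ol | CC[C@@](C)(O)C=C | intermediate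
32 | ethyl (E)-3-iodoacrylate | CCOC(=O)/C=C/I | starting material
33 | ethyl (2E,4E,6R)-6-hydroxy-6-methylocta-2,4-dienoate | CC[C@@](C)(O)/C=C/C=C/C(=O)OCC | intermediate
34 | ethyl (2E,4E,6R)-6-methyl-6-[(triethylsilyl)oxy]octa-2,4-dienoate | CC[C@@](C)(O[Si](CC)(CC)CC)/C=C/C=C/C(=O)OCC | intermediate
35 | (2E,4E,6R)-6-methyl-6-[(triethylsilyl)oxy]octa-2,4-dienoic acid | CC[C@@](C)(O[Si](CC)(CC)CC)/C=C/C=C/C(=O)O | intermediate
36 | mixed anhydride of 35 with 2,4,6-trichlorobenzoic acid | CC[C@@](C)(O[Si](CC)(CC)CC)/C=C/C=C/C(=O)OC(=O)c1c(Cl)cc(Cl)cc1Cl | intermediate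
37 | (1R,2S,8aR)-1,8a-dimethyl-6-oxo-1,2,6,7,8,8a-hexahydronaphthalen-2-yl (2E,4E,6R)-6-methyl-6-[(triethylsilyl)oxy]octa-2,4-dienoate | CC[C@@](C)(O[Si](CC)(CC)CC)/C=C/C=C/C(=O)O[C@H]1C=CC2=CC(=O)CC[C@]2(C)[C@H]1C | intermediate
38 | C6-O-TMS cross-conjugated trienol ether (C6=C7) of 37 | CC[C@@](C)(O[Si](CC)(CC)CC)/C=C/C=C/C(=O)O[C@H]1C=CC2=CC(O[Si](C)(C)C)=CC[C@]2(C)[C@H]1C | intermediate
39 | (7R)-7-[(trimethylsilyl)oxy] derivative of 37 | CC[C@@](C)(O[Si](CC)(CC)CC)/C=C/C=C/C(=O)O[C@H]1C=CC2=CC(=O)[C@H](O[Si](C)(C)C)C[C@]2(C)[C@H]1C | intermediate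
40 | (1R,2S,7R,8aR)-7-hydroxy-1,8a-dimethyl-6-oxo-1,2,6,7,8,8a-hexahydronaphthalen-2-yl (2E,4E,6R)-6-hydroxy-6-methylocta-2,4-dienoate | CC[C@@](C)(O)/C=C/C=C/C(=O)O[C@H]1C=CC2=CC(=O)[C@H](O)C[C@]2(C)[C@H]1C | target

**Step count**
Total: 22 steps. Longest linear sequence: 15 steps (steps 1–13, 21, 22); the acid 35 is made in 7 steps (14–20).

**Steps most likely to fail, with fallbacks**

Step 10. The tertiary C9 radical may be reduced by the stannane, or the vinyl ketone may be consumed by stannyl radical addition and oligomerisation, before the 6-endo closure takes place. The fallback sets out from 10 and closes ring B by ionic chemistry. O-Silylation of 10 with 15 (Et3N, CH2Cl2) would give ethyl 2-[(1R,4S)-4-{[(bromomethyl)dimethylsilyl]oxy}-2-methylcyclohex-2-en-1-yl]acetate F1. Tin-mediated 5-exo cyclisation of this ether in the presence of ethyl acrylate, with intermolecular Giese trapping of the C9 radical anti to the siloxane, would give the siloxane diester F2. Dieckmann condensation (KOt-Bu, THF) would then form ring B as the C7-carboxylate β-keto ester F3 or its C5-carboxylate regioisomer F4. Krapcho dealkoxycarbonylation of either (LiCl, wet DMSO, 140 °C) would come back to the route at 17.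

Step 22. Enolisation and epoxidation on the fully assembled ester may be unselective (competing deprotonation at C1, epoxidation of the dienoate, or loss of the allylic ester). The fallback sets out from 24 and hydroxylates C7 before the side chain is attached. Double deprotonation of 24 (KHMDS, 2.2 equiv, THF, –78 °C) and enolate oxidation with 2-(phenylsulfonyl)-3-phenyloxaziridine would give (3R,4aR,5R,6S)-3,6-dihydroxy-4a,5-dimethyl-4,4a,5,6-tetrahydronaphthalen-2(3H)-one F7. Selective silylation of the unhindered equatorial C7 hydroxyl (TBSCl, imidazole, DMF, 0 °C) would give the 3-[(tert-butyldimethylsilyl)oxy] ketone F8. Yamaguchi esterification of its C1 hydroxyl with 35 would give the bis-silylated ester F9, and HF·pyridine would remove both silyl groups and come back to the route at 40.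

Step 5. The reduction is a mismatched case: the catalyst must deliver hydride syn to the pseudoaxial C4 side chain, so the facial selectivity at C1 may be poor. The fallback sets out from 6 and uses the substrate's own bias followed by inversion. Luche reduction (NaBH4, CeCl3·7H2O, MeOH, –78 °C; axial attack anti to the side chain) would give the cis alcohol ethyl 2-[(1R,4R)-4-hydroxy-2-methylcyclohex-2-en-1-yl]acetate F5. Mitsunobu inversion (4-nitrobenzoic acid, PPh3, DIAD, THF) would give the (1R,4S) 4-nitrobenzoate F6. Ethanolysis (K2CO3, EtOH) would come back to the route at 10, bypassing 7–9.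

**Further compounds**
F1 | step 10 | ethyl 2-[(1R,4S)-4-{[(bromomethyl)dimethylsilyl]oxy}-2-methylcyclohex-2-en-1-yl]acetate | BrC[Si](C)(C)O[C@H]1CC[C@H](CC(=O)OCC)C(C)=C1
F2 | step 10 | siloxane diester (oxasilolane-fused cyclohexane with C4–CH2CO2Et and C9–CH2CH2CO2Et, C9 methyl cis to C10–CH2) | C[Si]1(C)C[C@H]2[C@@H](O1)CC[C@H](CC(=O)OCC)[C@]2(C)CCC(=O)OCC
F3 | step 10 | C7-ethoxycarbonyl derivative of 17 (β-keto ester, C7 epimers/enol) | C[Si]1(C)C[C@H]2[C@@H](O1)CC[C@@H]3CC(=O)C(C(=O)OCC)C[C@]23C
F4 | step 10 | C5-ethoxycarbonyl derivative of 17 (regioisomeric β-keto ester) | C[Si]1(C)C[C@H]2[C@@H](O1)CC[C@@H]3C(C(=O)OCC)C(=O)CC[C@]23C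
F5 | step 5 | ethyl 2-[(1R,4R)-4-hydroxy-2-methylcyclohex-2-en-1-yl]acetate | CCOC(=O)C[C@@H]1C(C)=C[C@H](O)CC1
F6 | step 5 | (1S,4R)-4-(2-ethoxy-2-oxoethyl)-3-methylcyclohex-2-en-1-yl 4-nitrobenzoate | CCOC(=O)C[C@@H]1C(C)=C[C@@H](OC(=O)c2ccc(cc2)[N+](=O)[O-])CC1
F7 | step 22 | (3R,4aR,5R,6S)-3,6-dihydroxy-4a,5-dimethyl-4,4a,5,6-tetrahydronaphthalen-2(3H)-one | C[C@H]1[C@@H](O)C=CC2=CC(=O)[C@H](O)C[C@]12C
F8 | step 22 | (3R,4aR,5R,6S)-3-[(tert-butyldimethylsilyl)oxy]-6-hydroxy-4a,5-dimethyl-4,4a,5,6-tetrahydronaphthalen-2(3H)-one | C[C@H]1[C@@H](O)C=CC2=CC(=O)[C@H](O[Si](C)(C)C(C)(C)C)C[C@]12C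
F9 | step 22 | (1R,2S,7R,8aR)-7-[(tert-butyldimethylsilyl)oxy]-1,8a-dimethyl-6-oxo-1,2,6,7,8,8a-hexahydronaphthalen-2-yl (2E,4E,6R)-6-methyl-6-[(triethylsilyl)oxy]octa-2,4-dienoate | CC[C@@](C)(O[Si](CC)(CC)CC)/C=C/C=C/C(=O)O[C@H]1C=CC2=CC(=O)[C@H](O[Si](C)(C)C(C)(C)C)C[C@]2(C)[C@H]1C
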